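## Retrosynthetic overview

1. The target is cut at the C3–O–C15′ ester into acid **25** (vinyl half A) and diol **31** (diol half B); the three remaining esters are cleaved last.
2. In each half the pyran ring (O–C8 bond) is closed last by acid cyclisation of a 13‑carbinol onto an 8(17)‑ene. C13 and C14 come from an (S)‑ or (R)‑glycerate vinyl ketone by Mukaiyama–Michael addition at C9 and chelation‑controlled MeMgBr addition; the vinyl group of half A is made from its 14,15‑diol.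
3. Both halves come from one silyl enol ether **11**, whose C10 quaternary centre is set by a Mukaiyama–Michael addition to enone **10**.
4. Key step: Ireland–Claisen [3,3] rearrangement of cis‑carveyl isobutyrate forges the C4–C5 bond and relays the (R)‑carvone stereocentre to C5; allylic oxidation and excision of the isopropenyl group then give **10**.
5. Ring order: the carbocycle (ring B) is bought as carvone, the pyran ring is formed last in each half, and the halves are joined at the end.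

Assumption: (R)‑(−)‑carvone and both enantiomers of methyl 2,2‑dimethyl‑1,3‑dioxolane‑4‑carboxylate are taken as cheap commercial chiral materials; locants C1–C20 are labdane locants of each half (C2, C3 = carboxyl carbons, ring B = C5–C10, O bridges C8 and C13; primed = half B).

## Route

Step 1
Reactants: 1 (R)‑(−)‑carvone
Product: 2 (1R,5R)‑cis‑carveol
Conditions: NaBH4, CeCl3·7H2O, MeOH, −20 °C
Reagents that add atoms: none
Why: Luche 1,2‑reduction, in which axial hydride delivery gives the pseudo‑equatorial carbinol cis to the isopropenyl group, so the new C–O centre is set by the carvone stereocentre.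

Step 2
Reactants: 2 (1R,5R)‑cis‑carveol
Product: 3 cis‑carveyl isobutyrate
Conditions: i‑PrCOCl, pyridine, 4‑(dimethylamino)pyridine (cat.), CH2Cl2, 0 °C → rt
Reagents that add atoms: isobutyryl chloride, CC(C)C(=O)Cl
Why: O‑acylation by nucleophilic acyl substitution, with no stereocentre touched.

Step 3
Reactants: 3 cis‑carveyl isobutyrate
Product: 6 2‑methyl‑2‑[(1S,5S)‑2‑methyl‑5‑(prop‑1‑en‑2‑yl)cyclohex‑2‑en‑1‑yl]propanoic acid, via silyl ketene acetal 4 (not isolated), via trimethylsilyl ester 5 (not isolated)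
Conditions: LiN(iPr)2, THF, −78 °C; Me3SiCl, −78 → 65 °C; then 1 M HCl
Reagents that add atoms: none
Why: Ireland–Claisen [3,3]‑sigmatropic rearrangement, in which the geometry‑free tetrasubstituted ketene acetal shifts suprafacially and places the CMe2CO2H group on C5 on the face of the departing C–O bond (cis to isopropenyl).

Step 4
Reactants: 6 Claisen acid
Product: 7 2‑(trimethylsilyl)ethyl ester of 6
Conditions: Me3SiCH2CH2OH, PPh3, diisopropyl azodicarboxylate, THF, 0 °C → rt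
Reagents that add atoms: 2‑(trimethylsilyl)ethanol, C[Si](C)(C)CCO
Why: Mitsunobu esterification, where the hindered carboxylate is the nucleophile at the activated primary carbinol carbon, so the bulk around the acid does not matter.

Step 5
Reactants: 7 silylethyl ester
Product: 8 isopropenyl enone (2‑methyl‑4‑oxo‑5‑isopropenylcyclohex‑2‑enyl ester)
Conditions: CrO3, 3,5‑dimethylpyrazole, CH2Cl2, −20 °C
Reagents that add atoms: chromium trioxide, O=[Cr](=O)=O
Why: Allylic oxidation by hexavalent chromium at the only unhindered allylic CH2 of the ring olefin (C8), the other ring allylic site being the neopentyl‑type C5–H.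

Step 6
Reactants: 8 isopropenyl enone
Product: 10 2‑(trimethylsilyl)ethyl 2‑methyl‑2‑[(1S)‑2‑methyl‑4‑oxocyclohex‑2‑en‑1‑yl]propanoate (enone), via methoxy hydroperoxide 9 (not isolated)
Conditions: O3, MeOH, −78 °C; then FeSO4·7H2O, PhSH, −78 °C → rt
Reagents that add atoms: none
Why: Hydrodealkenylation: ozone attacks only the electron‑rich isopropenyl group (Criegee methoxy hydroperoxide), divalent iron triggers β‑scission of the alkoxy radical, and the α‑keto radical takes H from PhSH, leaving C5 as the only stereocentre.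

Step 7
Reactants: 10 enone
Product: 11 tert‑butyldimethylsilyl enol ether with the C10 quaternary centre
Conditions: CH2=C(OMe)OSiMe2t‑Bu, (CF3SO2)2NH (2 mol %), CH2Cl2, −78 → −40 °C; Et3N
Reagents that add atoms: 1‑(tert‑butyldimethylsilyloxy)‑1‑methoxyethene, C=C(OC)O[Si](C)(C)C(C)(C)C
Why: Mukaiyama–Michael addition with silyl transfer, in which the ketene acetal enters C10 anti to the pseudo‑axial CMe2CO2R group on C5 (CH2CO2Me trans to it) and the regiodefined C8–C9 silyl enol ether is kept.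

Step 8
Reactants: 12 methyl (S)‑2,2‑dimethyl‑1,3‑dioxolane‑4‑carboxylate
Product: 14 1‑[(4S)‑2,2‑dimethyl‑1,3‑dioxolan‑4‑yl]prop‑2‑en‑1‑one, via Weinreb amide 13 (not isolated)
Conditions: MeNHOMe·HCl, i‑PrMgCl, THF, −20 °C; then CH2=CHMgBr, −20 → 0 °C; inverse quench into cold 1 M HCl
Reagents that add atoms: vinylmagnesium bromide, C=C[Mg]Br
Why: Ester aminolysis to the Weinreb amide followed by acyl substitution that stops at the ketone through the chelated tetrahedral intermediate, with the bought stereocentre untouched.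

Step 9
Reactants: 15 methyl (R)‑2,2‑dimethyl‑1,3‑dioxolane‑4‑carboxylate
Product: 17 1‑[(4R)‑2,2‑dimethyl‑1,3‑dioxolan‑4‑yl]prop‑2‑en‑1‑one, via Weinreb amide 16 (not isolated)
Conditions: MeNHOMe·HCl, i‑PrMgCl, THF, −20 °C; then CH2=CHMgBr, −20 → 0 °C; inverse quench into cold 1 M HCl
Reagents that add atoms: vinylmagnesium bromide, C=C[Mg]Br
Why: Same Weinreb ketone synthesis in the enantiomeric series, with the bought stereocentre untouched.

Step 10
Reactants: 11 silyl enol ether, 14 (S)‑vinyl ketone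
Product: 18 keto silyl enol ether of half A (8‑oxo, 13‑silyloxy‑12‑ene, 14S‑dioxolane)
Conditions: (CF3SO2)2NH (2 mol %), CH2Cl2, −78 °C; Et3N; then DBU, toluene, 50 °C
Reagents that add atoms: none
Why: Mukaiyama–Michael addition of C9 to the vinyl ketone with silyl transfer to the new enolate (C13 stays masked, the C8 ketone is freed), after which DBU equilibrates the epimerisable C9 to the equatorial side chain trans to CH2CO2Me.

Step 11
Reactants: 18 keto silyl enol ether of half A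
Product: 20 methylene ketone of half A (8(17)‑ene, 13‑ketone), via methylene silyl enol ether 19 (not isolated)
Conditions: Ph3PCH3Br, NaN(SiMe3)2, THF, 0 → 50 °C; then 0.5 M aq. HCl, THF, 0 °C
Reagents that add atoms: methyltriphenylphosphonium bromide, C[P+](c1ccccc1)(c1ccccc1)c1ccccc1.[Br-]
Why: Wittig methylenation of the only free ketone (C8) brings in C17, and brief dilute acid hydrolyses the silyl enol ether to the C13 ketone.

Step 12
Reactants: 20 methylene ketone of half A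
Product: 21 tertiary carbinol of half A (13R,14S)
Conditions: MgBr2·OEt2, CH2Cl2, −78 °C; then MeMgBr (Et2O), −78 °C
Reagents that add atoms: methylmagnesium bromide, C[Mg]Br
Why: Cram‑chelate‑controlled Grignard addition, in which magnesium bridges the C13 carbonyl and the C14 dioxolane oxygen and methyl enters from the C14–H face, giving 13R from the bought 14S centre.

Step 13
Reactants: 21 tertiary carbinol of half A
Product: 23 pyran diol of half A, via pyran acetonide 22 (not isolated)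
Conditions: p‑toluenesulfonic acid monohydrate (20 mol %), CH2Cl2, 0 °C → rt; then MeOH, 40 °C
Reagents that add atoms: none
Why: Brønsted‑acid Markovnikov hydroalkoxylation (the cationic course of labd‑8(17)‑en‑13‑ol to manoyl oxide), in which the C8 cation is captured by the 13‑OH anti to the axial C20 methyl to give the trans‑fused pyran with the C13–O bond intact, followed by transketalisation of the acetonide.

Step 14
Reactants: 23 pyran diol of half A
Product: 24 vinyl pyran diester of half A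
Conditions: PPh3, imidazole, I2, toluene, 90 °C
Reagents that add atoms: none
Why: Garegg–Samuelsson deoxygenation of the terminal vicinal diol to the vinyl group, which erases C14 and leaves C13 untouched.

Step 15
Reactants: 24 vinyl pyran diester of half A
Product: 25 acid of half A (free C3 acid, C2 methyl ester)
Conditions: Bu4NF, THF, 0 °C → rt; aq. NH4Cl
Reagents that add atoms: none
Why: Fluoride‑induced β‑elimination of the 2‑(trimethylsilyl)ethyl ester frees the hindered C3 acid without touching the methyl ester or the allylic ether.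

Step 16
Reactants: 11 silyl enol ether, 17 (R)‑vinyl ketone
Product: 26 keto silyl enol ether of half B (14R‑dioxolane)
Conditions: (CF3SO2)2NH (2 mol %), CH2Cl2, −78 °C; Et3N; then DBU, toluene, 50 °C
Reagents that add atoms: none
Why: Same Mukaiyama–Michael addition with silyl transfer and C9 equilibration as in step 10.

Step 17
Reactants: 26 keto silyl enol ether of half B
Product: 28 methylene ketone of half B, via methylene silyl enol ether 27 (not isolated)
Conditions: Ph3PCH3Br, NaN(SiMe3)2, THF, 0 → 50 °C; then 0.5 M aq. HCl, THF, 0 °C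
Reagents that add atoms: methyltriphenylphosphonium bromide, C[P+](c1ccccc1)(c1ccccc1)c1ccccc1.[Br-]
Why: Wittig methylenation at C8 and hydrolysis of the silyl enol ether, as in step 11.

Step 18
Reactants: 28 methylene ketone of half B
Product: 29 tertiary carbinol of half B (13S,14R)
Conditions: MgBr2·OEt2, CH2Cl2, −78 °C; then MeMgBr (Et2O), −78 °C
Reagents that add atoms: methylmagnesium bromide, C[Mg]Br
Why: Cram‑chelate‑controlled Grignard addition, mirror image of step 12, giving 13S from the bought 14R centre.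

Step 19
Reactants: 29 tertiary carbinol of half B
Product: 31 pyran diol of half B, via pyran acetonide 30 (not isolated)
Conditions: p‑toluenesulfonic acid monohydrate (20 mol %), CH2Cl2, 0 °C → rt; then MeOH, 40 °C
Reagents that add atoms: none
Why: Same acid hydroalkoxylation and acetonide removal as in step 13, with C8 set anti to the axial C20 methyl.

Step 20
Reactants: 25 acid of half A, 31 pyran diol of half B
Product: 33 protected dimer (C3 of half A esterified at O15′ of half B), via acid chloride 32 (not isolated)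
Conditions: 25, Me2C=C(Cl)NMe2, CH2Cl2, 0 °C → rt; then 31, pyridine, 4‑(dimethylamino)pyridine, CH2Cl2, 0 → 35 °C
Reagents that add atoms: none
Why: Neutral acid chloride formation with the α‑chloroenamine and nucleophile‑catalysed acylation, which takes place only at the primary 15′‑OH because the 14′‑OH is secondary and flanked by the quaternary C13′.

Step 21
Reactants: 33 protected dimer
Product: 35 CNP0107285.3 (target), via monoacid 34 (not isolated)
Conditions: Bu4NF, THF, rt; then LiOH, THF/MeOH/H2O, rt; cold 0.5 M HCl to pH 3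
Reagents that add atoms: lithium hydroxide, [Li+].[OH-]
Why: Fluoride cleavage of the silylethyl ester, then saponification of the two unhindered methyl esters, while the inter‑unit ester (fully substituted acyl carbon) resists LiOH at room temperature.

## Compound list

1 | (R)‑(−)‑carvone, (5R)‑2‑methyl‑5‑(prop‑1‑en‑2‑yl)cyclohex‑2‑en‑1‑one | O=C1C(C)=CC[C@@H](C(C)=C)C1 | starting material
2 | (1R,5R)‑2‑methyl‑5‑(prop‑1‑en‑2‑yl)cyclohex‑2‑en‑1‑ol (cis‑carveol) | O[C@H]1C(C)=CC[C@@H](C(C)=C)C1 | intermediate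
3 | (1R,5R)‑2‑methyl‑5‑(prop‑1‑en‑2‑yl)cyclohex‑2‑en‑1‑yl 2‑methylpropanoate | CC(C)C(=O)O[C@H]1C(C)=CC[C@@H](C(C)=C)C1 | intermediate
4 | trimethylsilyl ketene acetal of 3 | CC(C)=C(O[Si](C)(C)C)O[C@H]1C(C)=CC[C@@H](C(C)=C)C1 | intermediate
5 | trimethylsilyl 2‑methyl‑2‑[(1S,5S)‑2‑methyl‑5‑(prop‑1‑en‑2‑yl)cyclohex‑2‑en‑1‑yl]propanoate | C1=C(C)[C@@H](C(C)(C)C(=O)O[Si](C)(C)C)C[C@@H](C(C)=C)C1 | intermediate
6 | 2‑methyl‑2‑[(1S,5S)‑2‑methyl‑5‑(prop‑1‑en‑2‑yl)cyclohex‑2‑en‑1‑yl]propanoic acid | C1=C(C)[C@@H](C(C)(C)C(=O)O)C[C@@H](C(C)=C)C1 | intermediate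
7 | 2‑(trimethylsilyl)ethyl 2‑methyl‑2‑[(1S,5S)‑2‑methyl‑5‑(prop‑1‑en‑2‑yl)cyclohex‑2‑en‑1‑yl]propanoate | C1=C(C)[C@@H](C(C)(C)C(=O)OCC[Si](C)(C)C)C[C@@H](C(C)=C)C1 | intermediate
8 | 2‑(trimethylsilyl)ethyl 2‑methyl‑2‑[(1S,5S)‑2‑methyl‑4‑oxo‑5‑(prop‑1‑en‑2‑yl)cyclohex‑2‑en‑1‑yl]propanoate | O=C1C=C(C)[C@@H](C(C)(C)C(=O)OCC[Si](C)(C)C)C[C@H]1C(C)=C | intermediate
9 | analogue of 8 with the isopropenyl group changed to 1‑hydroperoxy‑1‑methoxyethyl (mixture at the new centre) | O=C1C=C(C)[C@@H](C(C)(C)C(=O)OCC[Si](C)(C)C)C[C@H]1C(C)(OC)OO | intermediate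
10 | 2‑(trimethylsilyl)ethyl 2‑methyl‑2‑[(1S)‑2‑methyl‑4‑oxocyclohex‑2‑en‑1‑yl]propanoate | O=C1C=C(C)[C@@H](C(C)(C)C(=O)OCC[Si](C)(C)C)CC1 | intermediate
11 | methyl 2‑[(1R,6S)‑3‑(tert‑butyldimethylsilyloxy)‑1‑methyl‑6‑{2‑methyl‑1‑oxo‑1‑[2‑(trimethylsilyl)ethoxy]propan‑2‑yl}cyclohex‑2‑en‑1‑yl]acetate | CC(C)(C)[Si](C)(C)OC1=C[C@](C)(CC(=O)OC)[C@@H](C(C)(C)C(=O)OCC[Si](C)(C)C)CC1 | intermediate
12 | methyl (S)‑2,2‑dimethyl‑1,3‑dioxolane‑4‑carboxylate | COC(=O)[C@@H]1COC(C)(C)O1 | starting material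
13 | (S)‑N‑methoxy‑N,2,2‑trimethyl‑1,3‑dioxolane‑4‑carboxamide | CON(C)C(=O)[C@@H]1COC(C)(C)O1 | intermediate
14 | 1‑[(4S)‑2,2‑dimethyl‑1,3‑dioxolan‑4‑yl]prop‑2‑en‑1‑one | C=CC(=O)[C@@H]1COC(C)(C)O1 | intermediate
15 | methyl (R)‑2,2‑dimethyl‑1,3‑dioxolane‑4‑carboxylate | COC(=O)[C@H]1COC(C)(C)O1 | starting material
16 | (R)‑N‑methoxy‑N,2,2‑trimethyl‑1,3‑dioxolane‑4‑carboxamide | CON(C)C(=O)[C@H]1COC(C)(C)O1 | intermediate
17 | 1‑[(4R)‑2,2‑dimethyl‑1,3‑dioxolan‑4‑yl]prop‑2‑en‑1‑one | C=CC(=O)[C@H]1COC(C)(C)O1 | intermediate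
18 | (5S,9S,10R,14S)‑13‑(tert‑butyldimethylsilyloxy)‑14,15‑(isopropylidenedioxy)‑8‑oxo‑16,17‑dinor‑2,3‑secolabd‑12‑ene‑2,3‑dioic acid 2‑methyl 3‑[2‑(trimethylsilyl)ethyl] diester (12E/Z mixture) | CC(C)(C)[Si](C)(C)OC(=CC[C@H]1[C@](C)(CC(=O)OC)[C@@H](C(C)(C)C(=O)OCC[Si](C)(C)C)CCC1=O)[C@@H]2COC(C)(C)O2 | intermediate
19 | (5S,9R,10S,14S)‑13‑(tert‑butyldimethylsilyloxy)‑14,15‑(isopropylidenedioxy)‑16‑nor‑2,3‑secolabda‑8(17),12‑diene‑2,3‑dioic acid 2‑methyl 3‑[2‑(trimethylsilyl)ethyl] diester | CC(C)(C)[Si](C)(C)OC(=CC[C@H]1[C@](C)(CC(=O)OC)[C@@H](C(C)(C)C(=O)OCC[Si](C)(C)C)CCC1=C)[C@@H]2COC(C)(C)O2 | intermediate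
20 | (5S,9R,10S,14S)‑14,15‑(isopropylidenedioxy)‑13‑oxo‑16‑nor‑2,3‑secolabd‑8(17)‑ene‑2,3‑dioic acid 2‑methyl 3‑[2‑(trimethylsilyl)ethyl] diester | O=C(CC[C@H]1[C@](C)(CC(=O)OC)[C@@H](C(C)(C)C(=O)OCC[Si](C)(C)C)CCC1=C)[C@@H]2COC(C)(C)O2 | intermediate
21 | (5S,9R,10S,13R,14S)‑13‑hydroxy‑14,15‑(isopropylidenedioxy)‑2,3‑secolabd‑8(17)‑ene‑2,3‑dioic acid 2‑methyl 3‑[2‑(trimethylsilyl)ethyl] diester | C[C@@](O)(CC[C@H]1[C@](C)(CC(=O)OC)[C@@H](C(C)(C)C(=O)OCC[Si](C)(C)C)CCC1=C)[C@@H]2COC(C)(C)O2 | intermediate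
22 | (5S,8S,9S,10R,13R,14S)‑8,13‑epoxy‑14,15‑(isopropylidenedioxy)‑2,3‑secolabdane‑2,3‑dioic acid 2‑methyl 3‑[2‑(trimethylsilyl)ethyl] diester | CC1(C)OC[C@H](O1)[C@@]2(C)CC[C@H]3[C@](C)(CC(=O)OC)[C@@H](C(C)(C)C(=O)OCC[Si](C)(C)C)CC[C@]3(C)O2 | intermediate
23 | (5S,8S,9S,10R,13R,14S)‑8,13‑epoxy‑14,15‑dihydroxy‑2,3‑secolabdane‑2,3‑dioic acid 2‑methyl 3‑[2‑(trimethylsilyl)ethyl] diester | OC[C@H](O)[C@@]1(C)CC[C@H]2[C@](C)(CC(=O)OC)[C@@H](C(C)(C)C(=O)OCC[Si](C)(C)C)CC[C@]2(C)O1 | intermediate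
24 | (5S,8S,9S,10R,13R)‑8,13‑epoxy‑2,3‑secolabd‑14‑ene‑2,3‑dioic acid 2‑methyl 3‑[2‑(trimethylsilyl)ethyl] diester | C=C[C@@]1(C)CC[C@H]2[C@](C)(CC(=O)OC)[C@@H](C(C)(C)C(=O)OCC[Si](C)(C)C)CC[C@]2(C)O1 | intermediate
25 | (5S,8S,9S,10R,13R)‑8,13‑epoxy‑2,3‑secolabd‑14‑ene‑2,3‑dioic acid 2‑methyl ester | C=C[C@@]1(C)CC[C@H]2[C@](C)(CC(=O)OC)[C@@H](C(C)(C)C(=O)O)CC[C@]2(C)O1 | intermediate
26 | (5S,9S,10R,14R) diastereomer of 18 (12E/Z mixture) | CC(C)(C)[Si](C)(C)OC(=CC[C@H]1[C@](C)(CC(=O)OC)[C@@H](C(C)(C)C(=O)OCC[Si](C)(C)C)CCC1=O)[C@H]2COC(C)(C)O2 | intermediate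
27 | (5S,9R,10S,14R) diastereomer of 19 | CC(C)(C)[Si](C)(C)OC(=CC[C@H]1[C@](C)(CC(=O)OC)[C@@H](C(C)(C)C(=O)OCC[Si](C)(C)C)CCC1=C)[C@H]2COC(C)(C)O2 | intermediate
28 | (5S,9R,10S,14R) diastereomer of 20 | O=C(CC[C@H]1[C@](C)(CC(=O)OC)[C@@H](C(C)(C)C(=O)OCC[Si](C)(C)C)CCC1=C)[C@H]2COC(C)(C)O2 | intermediate
29 | (5S,9R,10S,13S,14R)‑13‑hydroxy‑14,15‑(isopropylidenedioxy)‑2,3‑secolabd‑8(17)‑ene‑2,3‑dioic acid 2‑methyl 3‑[2‑(trimethylsilyl)ethyl] diester | C[C@](O)(CC[C@H]1[C@](C)(CC(=O)OC)[C@@H](C(C)(C)C(=O)OCC[Si](C)(C)C)CCC1=C)[C@H]2COC(C)(C)O2 | intermediate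
30 | (5S,8S,9S,10R,13S,14R)‑8,13‑epoxy‑14,15‑(isopropylidenedioxy)‑2,3‑secolabdane‑2,3‑dioic acid 2‑methyl 3‑[2‑(trimethylsilyl)ethyl] diester | CC1(C)OC[C@@H](O1)[C@]2(C)CC[C@H]3[C@](C)(CC(=O)OC)[C@@H](C(C)(C)C(=O)OCC[Si](C)(C)C)CC[C@]3(C)O2 | intermediate
31 | (5S,8S,9S,10R,13S,14R)‑8,13‑epoxy‑14,15‑dihydroxy‑2,3‑secolabdane‑2,3‑dioic acid 2‑methyl 3‑[2‑(trimethylsilyl)ethyl] diester | OC[C@@H](O)[C@]1(C)CC[C@H]2[C@](C)(CC(=O)OC)[C@@H](C(C)(C)C(=O)OCC[Si](C)(C)C)CC[C@]2(C)O1 | intermediate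
32 | C3 acid chloride of 25 | C=C[C@@]1(C)CC[C@H]2[C@](C)(CC(=O)OC)[C@@H](C(C)(C)C(=O)Cl)CC[C@]2(C)O1 | intermediate
33 | protected dimer: 15′‑O ester of 31 with the C3 acid of 25 (two methyl esters, one 2‑(trimethylsilyl)ethyl ester, free 14′‑OH) | C=C[C@@]1(C)CC[C@H]2[C@](C)(CC(=O)OC)[C@@H](C(C)(C)C(=O)OC[C@@H](O)[C@]3(C)CC[C@H]4[C@](C)(CC(=O)OC)[C@@H](C(C)(C)C(=O)OCC[Si](C)(C)C)CC[C@]4(C)O3)CC[C@]2(C)O1 | intermediate
34 | dimer with free 3′‑acid and both methyl esters intact | C=C[C@@]1(C)CC[C@H]2[C@](C)(CC(=O)OC)[C@@H](C(C)(C)C(=O)OC[C@@H](O)[C@]3(C)CC[C@H]4[C@](C)(CC(=O)OC)[C@@H](C(C)(C)C(=O)O)CC[C@]4(C)O3)CC[C@]2(C)O1 | intermediate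
35 | CNP0107285.3: half A (5S,8S,9S,10R,13R) joined through C3 to O15′ of half B (5′S,8′S,9′S,10′R,13′S,14′R) | C=C[C@@]1(C)CC[C@H]2[C@](C)(CC(=O)O)[C@@H](C(C)(C)C(=O)OC[C@@H](O)[C@]3(C)CC[C@H]4[C@](C)(CC(=O)O)[C@@H](C(C)(C)C(=O)O)CC[C@]4(C)O3)CC[C@]2(C)O1 | target

## Step count and weak points

Total step count: 21. Longest linear sequence: 15 steps (steps 1–7, 10–15, 20, 21).

Most likely to fail, first: step 7, because the Mukaiyama–Michael addition must build the C10 quaternary centre next to the carbon carrying the tertiary ester group. The fallback sets out from 10 and comes back at 11. A [2+2] photocycloaddition of 10 with allene (hν above 300 nm, CH2Cl2, −78 °C) is insensitive to the crowding and adds anti to the C5 side chain, giving the cis‑fused methylenecyclobutane photoadduct F1. Ozonolysis (O3, CH2Cl2/MeOH, −78 °C; Me2S) gives the 2‑acylcyclobutanone F2. One equivalent of NaOMe in THF at −40 °C then opens the strained cyclobutanone by retro‑Claisen cleavage; the ring carbonyl carbon becomes the CH2CO2Me group on C10 and the C8–C9 enolate is released regiospecifically, and t‑BuMe2SiCl traps it as 11.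

Second: step 13 (and its twin, step 19), because the cationic ring closure may give olefin isomers or the cis‑fused ether.

Third: step 14, because the Garegg–Samuelsson deoxygenation has to activate a secondary hydroxyl next to a quaternary ether carbon. The fallback sets out from 23 and comes back at 24. 1,1′‑Thiocarbonyldiimidazole in toluene at 80 °C gives the cyclic thionocarbonate F3, and heating with P(OMe)3 at 120 °C (Corey–Winter olefination, a concerted syn cycloreversion) gives 24.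

## Further compounds

F1 | step 7 | 2‑(trimethylsilyl)ethyl 2‑methyl‑2‑(1‑methyl‑7‑methylidene‑5‑oxobicyclo[4.2.0]octan‑2‑yl)propanoate, cis‑fused, cyclobutane anti to the side chain | C=C1C[C@]2(C)[C@@H](C(C)(C)C(=O)OCC[Si](C)(C)C)CCC(=O)[C@H]12
F2 | step 7 | 2‑(trimethylsilyl)ethyl 2‑(1‑methyl‑5,7‑dioxobicyclo[4.2.0]octan‑2‑yl)‑2‑methylpropanoate, cis‑fused | O=C1C[C@]2(C)[C@@H](C(C)(C)C(=O)OCC[Si](C)(C)C)CCC(=O)[C@H]12
F3 | step 14 | 14,15‑cyclic thionocarbonate of 23 | S=C1OC[C@H](O1)[C@@]2(C)CC[C@H]3[C@](C)(CC(=O)OC)[C@@H](C(C)(C)C(=O)OCC[Si](C)(C)C)CC[C@]3(C)O2
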